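A small charge of G, 0.500 equiv, lets at most half of X react.

the same everywhere: X 2.1 M

| run | G | remark | time |
|---|---|---|---|
| grey | 0.50 equiv | the very flask that is asked about, followed so far |  |
| flask | 0.500 equiv |  | 12 min |

grey run (percent of the X charged)

| time / s | E / % | L / % |
|---|---|---|
| 12.0 | 3.1 | 1.3 |
| 25.0 | 5.0 | 3.4 |
| 40.0 | 5.5 | 3.5 |
| 50.0 | 7.1 | 4.5 |
| 60.0 | 8.9 | 4.9 |
| 80.0 | 8.6 | 6.6 |

(scatter of a reading: 0.5 percentage points)

- the analysis behind the earlier runs scatters by 0.5 percentage points, standard deviation
- steps that have been proposed: X + G -> E + Z; E <-> L; E <-> D; L <-> J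

- the moment within 12 min at which there is most E
- the amount of E, in percent of the X charged, at that time

E and L rise together. So from 25.0 s on we add up each column and take the E share, E over E plus L: 0.605, as read. We therefore treat E ⇌ L as a fast balance, a pre-equilibrium, and reckon with E plus L as one pool.

That pool gained 8.4 percentage points by 25.0 s, but 3.6 points from 50.0 s to 80.0 s, when it stood at 15.2%. The proposed steps let it leak into D and J. So we expect E to top out within a few minutes, a little above 9.20%.

The forecast says 18% at 6 min: “a broad maximum near 6 min”.

The flask gives 10.3% at 2.76 min.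

    X + G → E + Z (k = 0.210 /M/min)
    E ⇌ L (K = 0.740, k = 8.20 /min)
    E ⇌ D (K = 20.0, k = 0.230 /min)
    L ⇌ J (K = 2.60, k = 0.810 /min)

In the flask at that time E and L stand at 10.3% and 7.32%, and our share of their sum gives 10.7%. The relaxation half-life of E and D by the step E ⇌ D alone, 2.87 min, is shorter than the 6.1 min half-life of X by the step X + G → E + Z at 1.73 min. At 1.73 min the flask makes E 1.19 times as fast as it uses it, each step taken net. The neighbour flask with 1.20 equiv of G ends with E plus L at 22.8%; the share makes E 13.8%, and that flask holds 13.1%.

The readings are calculated with constants of no real substance; scatter was added.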